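I run the dusk flask, and I want to know what stands in it at 40 h and which remedy pays.

| flask | substrate | partner | temperature | remark | time |
|---|---|---|---|---|---|
| dusk | 0.091 M | 1.3 equiv | 25 °C | the very flask that is asked about, followed so far |  |
| winter | 0.18 M | 1.3 equiv | 20 °C | run made earlier |  |
| flask | 0.091 M | 1.30 equiv | 25 °C |  | 40 h |

dusk run (percent of the substrate charged)

| time / h | first product / % |
|---|---|
| 2.00 | 26 |
| 6.00 | 29 |
| 12.0 | 25 |
| 20.0 | 18 |
| 25.0 | 19 |
| 30.0 | 15 |

winter run (percent of the substrate charged)

| time / min | first product / % |
|---|---|
| 15.0 | 11 |
| 30.0 | 16 |
| 40.0 | 18 |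
| 60.0 | 19 |
| 80.0 | 23 |

(each reading ± 2 percentage points)

- first product, in percent of the substrate first charged, at 40 h
- the remedy with the largest gain of first product, or "none" below 2 percentage points (larch / alder / ash / elm / none)
- first product present, in percent of the substrate first charged, after ash
- first product present, in percent of the substrate first charged, after elm

- larch: change nothing and wait 12 h more
- alder: at 40 h add partner, 100% of the amount charged, then wait 12 h
- ash: at 40 h take out 90% of the by-product then present, then wait 12 h
- elm: at 40 h raise the temperature by 20 K, then wait 12 h

- additions leave the volume as it is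

Two numbers puzzle me. Dusk was charged 1.3 equiv of partner, more than the substrate, yet first product reads at best 29% at 6.00 h and then sinks to 15% at 30.0 h. The winter run, at twice the concentration and colder, reads 23% at 80.0 min and bends as well.

I clear this up by supposing that partner goes elsewhere besides into first product. So I divide the rate of partner loss by the rate of first product gain, and time drops out. Taken from the start to the peak, and counting the charge as the partner lost, a supposition of mine, this gives the partner price, the equivalents of partner charged per equivalent of first product standing at the peak: 4.48, a reading that carries the scatter of its peak. At that price, the fresh charge of alder buys about 29.0% before any fade, and the other remedies bring no partner, so I choose alder.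

The forecast gives 11% (8% to 14%), 9% after ash (6% to 14%) and 3% after elm (0.5% to 8%). It also names alder, on its own grounds: “Adding partner pulls remaining substrate into product”. It expects about 20% there, decaying to about 13%, whereas my 29.0% is an addition to what stands, before any fade, so the two differ.

The flask gives 10.1%, it holds 9.81% after ash and 2.08% after elm, and alder is best with a gain of 7.5 percentage points.

    substrate + partner → first product + by-product (k = 2.70 M⁻¹ h⁻¹, Ea = 64.0 kJ mol⁻¹)
    partner + first product → bis adduct + by-product (k = 1.20 M⁻¹ h⁻¹, Ea = 62.0 kJ mol⁻¹)
    partner + bis adduct → triple product + by-product (k = 12.0 M⁻¹ h⁻¹, Ea = 56.0 kJ mol⁻¹)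
    2 partner → homo dimer (k = 3.80 M⁻¹ h⁻¹, Ea = 67.0 kJ mol⁻¹)
    first product + by-product → side product (k = 1.30 M⁻¹ h⁻¹, Ea = 72.0 kJ mol⁻¹)
    (constants at 25 °C)

Partner, the limiting reagent despite its excess, stands at 0.0105% of its own charge at 40.0 h, with substrate at 55.6%. Alder's second charge pays 17.4 equivalents per equivalent gained, dearer than 4.48, and that gain is net of the fade over 12 h. The neighbour kept at 10 °C has the same charge: at my price its 1.30 equiv buys 29.0%, and it holds 27.7% at 40.0 h.

The data come from a simulation with made-up constants, noise included.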